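A direct plan would start from 3',4'-dihydroxyacetophenone A1, benzylate O4 and allylate O3, and lengthen the acetyl group by two Claisen condensations,
saponification and diazomethane acylation to the 6-aryl-4-pyranone diazoketone A2; ring A would be closed last.
Light would turn A2 into a ketene that would add (triisopropylsilyloxy)ethyne A3, ring-open and electrocyclize onto pyranone C3 to the protected luteolin A4;
unmasking, sulfation and hydrogenolysis would follow. Its weakest steps would be:
(a) this benzannulation, a ring closure left to chance on the most advanced material, since a pyranone C2=C3 bond is untested as the alkene of a vinylketene;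
(b) the six-step run from ketone to diazoketone (hydroxide on a base-sensitive pyranone, diazomethane next to a Michael acceptor), which would only rebuild a phloroglucinol ring that can be bought;
(c) the opening mono-benzylation of the catechol, whose O4 selectivity would rest on a small acidity difference alone.

Plan of the new route
The retrosynthesis cuts the two O–S bonds and then only the C2–C1' bond between ring C and ring B.
Rings A and C come fused and finished as 5,7-dihydroxychromone, ring B as catechol monobenzyl ether; no ring is closed anywhere.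
The enabling feature is C2–H of ring C: C2 is the β-carbon of the vinylogous ester O1–C2=C3–C4=O, so an aryl–palladium species delivers its aryl group there, and C2–C1' is the only bond joining the two halves.
O7 versus O5 is set by chelation of the 5-OH to C4=O; O3' versus O4' is set by an ester-versus-ether directed bromination of ring B.
Hence no late benzannulation, no diazo compound and no selective catechol alkylation occur.

Key step: step 6

Assumption: 5,7-dihydroxychromone and 2-(benzyloxy)phenol are bought; the target is the free bis(hydrogen sulfate) as drawn and would be kept as its disodium salt until the last operation.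

Step 1
Reactants: 1 5,7-dihydroxy-4H-chromen-4-one
Product: 2 5-hydroxy-7-(methoxymethoxy)-4H-chromen-4-one
Conditions: MOMCl (1.1 equiv), i-Pr2NEt (1.5 equiv), DMF–CH2Cl2, 0 → 25 °C
Reagents that add atoms: chloromethyl methyl ether, COCCl
Why: Williamson-type O-alkylation at the only acidic, non-chelated phenol, since the 7-OH is conjugated with C4=O while the 5-OH is locked in a hydrogen bond to that carbonyl, so one equivalent of the chloride should alkylate O7 alone.

Step 2
Reactants: 2 5-hydroxy-7-(methoxymethoxy)-4H-chromen-4-one
Product: 3 5-(benzyloxy)-7-(methoxymethoxy)-4H-chromen-4-one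
Conditions: BnBr (1.5 equiv), K2CO3 (2 equiv), Bu4NI (cat.), DMF, 60 °C
Reagents that add atoms: benzyl bromide, BrCc1ccccc1
Why: Williamson etherification of the chelated 5-OH, the only phenol left, which needs carbonate in DMF with iodide catalysis and warming, conditions to which the acetal at O7 is stable.

Step 3
Reactants: 4 2-(benzyloxy)phenol
Product: 5 2-(benzyloxy)phenyl pivalate
Conditions: PivCl (1.2 equiv), Et3N (1.5 equiv), DMAP (5 mol %), CH2Cl2, 0 → 25 °C
Reagents that add atoms: pivaloyl chloride, CC(C)(C)C(Cl)=O
Why: DMAP-catalysed esterification of the single phenol, which turns the stronger donor oxygen into a weak one for the next step.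

Step 4
Reactants: 5 2-(benzyloxy)phenyl pivalate
Product: 6 2-(benzyloxy)-5-bromophenyl pivalate
Conditions: NBS (1.05 equiv), MeCN, 25 °C, dark
Reagents that add atoms: N-bromosuccinimide, O=C1CCC(=O)N1Br
Why: Electrophilic aromatic bromination, in which the ether oxygen is a far stronger para director than the acylated oxygen, so bromine should enter para to the benzyloxy group at the carbon that becomes C1', with O4' benzylated and O3' acylated.

Step 5
Reactants: 6 2-(benzyloxy)-5-bromophenyl pivalate
Product: 7 2-(benzyloxy)-5-(4,4,5,5-tetramethyl-1,3,2-dioxaborolan-2-yl)phenyl pivalate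
Conditions: B2pin2 (1.2 equiv), PdCl2(dppf) (3 mol %), KOAc (3 equiv), 1,4-dioxane, 85 °C
Reagents that add atoms: bis(pinacolato)diboron, CC1(C)OB(OC1(C)C)B1OC(C)(C)C(C)(C)O1
Why: Miyaura borylation of the aryl bromide through zerovalent palladium, with acetate as a base mild enough to spare the aryl pivalate and the benzyl ether.

Step 6
Reactants: 3 5-(benzyloxy)-7-(methoxymethoxy)-4H-chromen-4-one; 7 2-(benzyloxy)-5-(4,4,5,5-tetramethyl-1,3,2-dioxaborolan-2-yl)phenyl pivalate (1.8 equiv)
Product: 8 2-(benzyloxy)-5-[5-(benzyloxy)-7-(methoxymethoxy)-4-oxo-4H-chromen-2-yl]phenyl pivalate (5,4'-di-O-benzyl-7-O-methoxymethyl-3'-O-pivaloylluteolin)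
Conditions: Pd(OCOCF3)2 (15 mol %), 5-nitro-1,10-phenanthroline (20 mol %), O2 (1 atm), DMSO, 100 °C
Reagents that add atoms: none
Why: Oxidative boron Heck reaction: the aryl group passes from boron to ligated divalent palladium, the aryl–palladium bond adds syn across C2=C3 with the aryl group going to C2, the β-carbon of the vinylogous ester, and palladium to C3 as a palladium enolate; equilibration of this enolate through its oxygen-bound form lets the C2 hydrogen reach palladium for β-hydride elimination (or the enolate is protonated and the flavanone is dehydrogenated by the same catalyst), and O2 returns zerovalent palladium to the divalent state. The closest known reaction type is the arylation of chromones and chromanones at C2 with arylboron compounds under divalent palladium and an oxidant, which gives flavones. No ring is closed and no stereocentre remains, since the sp3 centre formed at C2 in the adduct is lost when the C2=C3 bond returns. The step needs C2 over C3 and over the electron-rich C6–H and C8–H of ring A: carbopalladation by a preformed aryl–palladium species follows the polarity of the enone, whereas C3, C6 and C8 could react only by electrophilic palladation, which the chelating nitrogen ligand disfavours. The benzyl ether at O5 keeps the 5-oxygen and C4=O from chelating palladium, and the pivalate, the acetal and the benzyl ethers should be inert to the neutral conditions.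

Step 7
Reactants: 8 2-(benzyloxy)-5-[5-(benzyloxy)-7-(methoxymethoxy)-4-oxo-4H-chromen-2-yl]phenyl pivalate
Product: 10 5-(benzyloxy)-2-[4-(benzyloxy)-3-hydroxyphenyl]-7-hydroxy-4H-chromen-4-one (5,4'-di-O-benzylluteolin), via methoxymethyl ether 9 (not isolated)
Conditions: K2CO3 (3 equiv), MeOH–THF (1:1), 40 °C; then HCl (6 M aq., to pH 1), 45 °C
Reagents that add atoms: none
Why: Methanolysis (transesterification) of the aryl pivalate followed in the same pot by acid-catalysed acetal cleavage of the methoxymethyl ether, both benzyl ethers being stable to carbonate and to dilute acid at this temperature, while any ring C opened by base would re-close under the acid.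

Step 8
Reactants: 10 5-(benzyloxy)-2-[4-(benzyloxy)-3-hydroxyphenyl]-7-hydroxy-4H-chromen-4-one
Product: 11 disodium 5,4'-di-O-benzylluteolin 7,3'-disulfate
Conditions: SO3·pyridine (6 equiv), pyridine, 25 → 40 °C; then aq. NaHCO3; reversed-phase chromatography
Reagents that add atoms: sulfur trioxide–pyridine complex, [O-]S(=O)(=O)[n+]1ccccc1; sodium hydrogen carbonate, [Na+].OC([O-])=O (supplies the sodium ions)
Why: O-Sulfation of phenols with an SO3–amine complex, in which only O7 and O3' carry hydrogen, so the 7,3' pattern is fixed by the benzyl ethers at O5 and O4' and not by relative reactivity.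

Step 9
Reactants: 11 disodium 5,4'-di-O-benzylluteolin 7,3'-disulfate
Product: 13 luteolin 7,3'-disulfate, via disodium salt 12 (not isolated)
Conditions: H2 (1 atm), Pd/C (10 wt %), MeOH–H2O, 25 °C; filtration; then sulfonic acid resin (H+ form), H2O, 0 °C; lyophilisation
Reagents that add atoms: none
Why: Hydrogenolysis of the two benzyl aryl ethers on Pd/C, to which aryl sulfate salts and the flavone C2=C3 bond should be inert at 1 atm, followed by cation exchange of sodium for hydrogen in the cold.

Compound list
1 | 5,7-dihydroxy-4H-chromen-4-one (5,7-dihydroxychromone) | O=c1ccoc2cc(O)cc(O)c12 | starting material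
2 | 5-hydroxy-7-(methoxymethoxy)-4H-chromen-4-one | O=c1ccoc2cc(OCOC)cc(O)c12 | intermediate
3 | 5-(benzyloxy)-7-(methoxymethoxy)-4H-chromen-4-one | O=c1ccoc2cc(OCOC)cc(OCc3ccccc3)c12 | intermediate
4 | 2-(benzyloxy)phenol | Oc1ccccc1OCc1ccccc1 | starting material
5 | 2-(benzyloxy)phenyl pivalate | CC(C)(C)C(=O)Oc1ccccc1OCc1ccccc1 | intermediate
6 | 2-(benzyloxy)-5-bromophenyl pivalate | CC(C)(C)C(=O)Oc1cc(Br)ccc1OCc1ccccc1 | intermediate
7 | 2-(benzyloxy)-5-(4,4,5,5-tetramethyl-1,3,2-dioxaborolan-2-yl)phenyl pivalate | CC(C)(C)C(=O)Oc1cc(B2OC(C)(C)C(C)(C)O2)ccc1OCc1ccccc1 | intermediate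
8 | 2-(benzyloxy)-5-[5-(benzyloxy)-7-(methoxymethoxy)-4-oxo-4H-chromen-2-yl]phenyl pivalate | O=c1cc(-c2ccc(OCc3ccccc3)c(OC(=O)C(C)(C)C)c2)oc2cc(OCOC)cc(OCc3ccccc3)c12 | intermediate
9 | 5-(benzyloxy)-2-[4-(benzyloxy)-3-hydroxyphenyl]-7-(methoxymethoxy)-4H-chromen-4-one (not isolated) | O=c1cc(-c2ccc(OCc3ccccc3)c(O)c2)oc2cc(OCOC)cc(OCc3ccccc3)c12 | intermediate
10 | 5-(benzyloxy)-2-[4-(benzyloxy)-3-hydroxyphenyl]-7-hydroxy-4H-chromen-4-one (5,4'-di-O-benzylluteolin) | O=c1cc(-c2ccc(OCc3ccccc3)c(O)c2)oc2cc(O)cc(OCc3ccccc3)c12 | intermediate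
11 | disodium 5,4'-di-O-benzylluteolin 7,3'-disulfate | O=c1cc(-c2ccc(OCc3ccccc3)c(OS(=O)(=O)[O-])c2)oc2cc(OS(=O)(=O)[O-])cc(OCc3ccccc3)c12.[Na+].[Na+] | intermediate
12 | disodium luteolin 7,3'-disulfate (not isolated) | O=c1cc(-c2ccc(O)c(OS(=O)(=O)[O-])c2)oc2cc(OS(=O)(=O)[O-])cc(O)c12.[Na+].[Na+] | intermediate
13 | luteolin 7,3'-disulfate | O=c1cc(-c2ccc(O)c(OS(=O)(=O)O)c2)oc2cc(OS(=O)(=O)O)cc(O)c12 | target

Total step count: 9. Longest linear sequence: 7 steps (steps 3 to 9, from 2-(benzyloxy)phenol); the chromone branch joins after 2 steps.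

Steps most likely to fail

Step 6. The pinacol boronate may transmetalate slowly and be lost to oxidation or protodeboronation under O2, or the reaction may stall at the conjugate adduct. The fallback sets out from 3 and 7 and separates addition from oxidation. Conjugate addition under argon (Pd(OCOCF3)2, 2,2'-bipyridine, AcOH–THF–H2O, 60 °C), where the palladium enolate is protonated instead of eliminated, should give the racemic flavanone 5-(benzyloxy)-2-[4-(benzyloxy)-3-(pivaloyloxy)phenyl]-7-(methoxymethoxy)chroman-4-one F1. A separate dehydrogenation (DDQ, 1,4-dioxane, 90 °C) would then return to 8.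

Step 8. Sulfation of the hindered 3'-OH may stop at the monosulfate, and the salts may be hard to separate and may lose sulfate on acidic supports. The fallback sets out from 10 and carries the sulfates as neutral diesters. 2,2,2-Trichloroethyl chlorosulfate (Et3N, DMAP, THF, 0 → 25 °C) should give 5,4'-di-O-benzylluteolin 7,3'-bis(2,2,2-trichloroethyl sulfate) F2, which can be purified on silica. Pd/C with HCO2NH4 in MeOH should then cleave both trichloroethyl groups and both benzyl ethers to diammonium luteolin 7,3'-disulfate F3, which the acid resin at 0 °C would convert to 13.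

Step 7. The acid stage may strip the 5-O-benzyl ether, which the neighbouring carbonyl labilises, and the base stage may open ring C. The fallback sets out from 3 and moves the acid step to the chromone, where any loss of benzyl would fall on cheap early material. Acetal cleavage there (HCl, MeOH, 40 °C) should give 5-(benzyloxy)-7-hydroxy-4H-chromen-4-one F4, and acylation (PivCl, Et3N, DMAP, CH2Cl2) should give 5-(benzyloxy)-4-oxo-4H-chromen-7-yl pivalate F5. Coupling with 7 under the conditions of step 6 should give 5,4'-di-O-benzyl-7,3'-di-O-pivaloylluteolin F6, and K2CO3 in MeOH–THF alone would return to 10, so that the flavone never meets acid.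

Further compounds
F1 | step 6 | racemic 5-(benzyloxy)-2-[4-(benzyloxy)-3-(pivaloyloxy)phenyl]-7-(methoxymethoxy)chroman-4-one | O=C1CC(c2ccc(OCc3ccccc3)c(OC(=O)C(C)(C)C)c2)Oc2cc(OCOC)cc(OCc3ccccc3)c12
F2 | step 8 | 5,4'-di-O-benzylluteolin 7,3'-bis(2,2,2-trichloroethyl sulfate) | O=c1cc(-c2ccc(OCc3ccccc3)c(OS(=O)(=O)OCC(Cl)(Cl)Cl)c2)oc2cc(OS(=O)(=O)OCC(Cl)(Cl)Cl)cc(OCc3ccccc3)c12
F3 | step 8 | diammonium luteolin 7,3'-disulfate | O=c1cc(-c2ccc(O)c(OS(=O)(=O)[O-])c2)oc2cc(OS(=O)(=O)[O-])cc(O)c12.[NH4+].[NH4+]
F4 | step 7 | 5-(benzyloxy)-7-hydroxy-4H-chromen-4-one | O=c1ccoc2cc(O)cc(OCc3ccccc3)c12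
F5 | step 7 | 5-(benzyloxy)-4-oxo-4H-chromen-7-yl pivalate | O=c1ccoc2cc(OC(=O)C(C)(C)C)cc(OCc3ccccc3)c12
F6 | step 7 | 5,4'-di-O-benzyl-7,3'-di-O-pivaloylluteolin | O=c1cc(-c2ccc(OCc3ccccc3)c(OC(=O)C(C)(C)C)c2)oc2cc(OC(=O)C(C)(C)C)cc(OCc3ccccc3)c12
A1 | direct plan | 3',4'-dihydroxyacetophenone | CC(=O)c1ccc(O)c(O)c1
A2 | direct plan | 2-(diazoacetyl)-6-[3-(allyloxy)-4-(benzyloxy)phenyl]-4H-pyran-4-one | [N-]=[N+]=CC(=O)c1cc(=O)cc(-c2ccc(OCc3ccccc3)c(OCC=C)c2)o1
A3 | direct plan | (triisopropylsilyloxy)ethyne | C#CO[Si](C(C)C)(C(C)C)C(C)C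
A4 | direct plan | 3'-O-allyl-4'-O-benzyl-7-O-(triisopropylsilyl)luteolin | O=c1cc(-c2ccc(OCc3ccccc3)c(OCC=C)c2)oc2cc(O[Si](C(C)C)(C(C)C)C(C)C)cc(O)c12
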